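**Plan**
Ring labels: the upper guibourtinidol unit has rings A (benzo), B (4-hydroxyphenyl) and C (pyran). The lower fisetinidol unit has rings D (benzo), E (catechol) and F (pyran).
Retrosynthesis: O1–C2 of ring F is cut first and C2(F) is re-hung on O3(C), which gives an isomeric isochroman (temporary ring G). Then C1'(E)–C2(F) is cut (oxa-Pictet–Spengler) to give 4-arylflavan-3-ol 10 and α-benzoyloxy aldehyde 15. Compound 10 is cut at C4(C)–C6'(E), then at O1–C2(C), the epoxide and the enone C=C.
Enabling feature: O3(C)–C3(C)–C4(C)–C6'(E)–C1'(E) is a 2-arylethanol. With one incoming carbon these atoms close a six-membered ring, and C1'(E) is para to O4'. The molecule's own 3-OH therefore steers an oxocarbenium carbon to the hindered C1'(E), past the more nucleophilic rings A and D.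
Forward order: ring C (epoxychalcone closure), C4 arylation (ring E), temporary ring G (fragment union), ring switch G to F, deprotection.
Stereochemistry: C2/C3(C) come from the Juliá–Colonna epoxidation and C4(C) from anti attack on the flavan-4-yl cation. C3(F) comes from enamine-catalysed α-benzoyloxylation and C2(F) from benzoate participation with inversion in the ring switch.

Key step: step 10

Remark 1: ring E keeps the locants of the target throughout. C6'(E) is bonded to C4(C), C1'(E) is the neighbouring CH, O4' is para to C1' and O3' is para to C6'.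
Remark 2: the sense of induction in step 9 is taken from the steric-shielding enamine model. Any enantiomeric leakage from steps 3 and 9 should leave as a diastereomer when 17 is purified.

Step 1
Reactants: 1 1-[4-(benzyloxy)-2-hydroxyphenyl]ethan-1-one
Product: 2 1-[4-(benzyloxy)-2-(methoxymethoxy)phenyl]ethan-1-one
Conditions: NaH, MOMCl, DMF, 0 °C to rt
Reagents that add atoms: chloromethyl methyl ether (MOMCl), COCCl
Why: Williamson-type O-alkylation of the chelated phenol, which must be masked so that the chalcone does not close to a flavanone or aurone under the basic peroxide of step 3.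

Step 2
Reactants: 2 1-[4-(benzyloxy)-2-(methoxymethoxy)phenyl]ethan-1-one; 3 4-(benzyloxy)benzaldehyde
Product: 4 (E)-1-[4-(benzyloxy)-2-(methoxymethoxy)phenyl]-3-[4-(benzyloxy)phenyl]prop-2-en-1-one
Conditions: KOH, EtOH, rt
Reagents that add atoms: none
Why: Claisen–Schmidt condensation, in which E1cB dehydration gives the thermodynamically preferred E enone.

Step 3
Reactants: 4 (E)-chalcone
Product: 5 [4-(benzyloxy)-2-(methoxymethoxy)phenyl]{(2R,3S)-3-[4-(benzyloxy)phenyl]oxiran-2-yl}methanone
Conditions: poly-L-leucine, urea·H2O2, DBU, THF, rt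
Reagents that add atoms: urea–hydrogen peroxide, OO.NC(N)=O
Why: Juliá–Colonna epoxidation (Weitz–Scheffer mechanism), in which the helical poly-L-leucine binds the enone and delivers hydroperoxide to one face, so the trans epoxide should form as αR,βS.

Step 4
Reactants: 5 (αR,βS)-epoxychalcone MOM ether
Product: 7 (2R,3R)-7-(benzyloxy)-2-[4-(benzyloxy)phenyl]-3-hydroxychroman-4-one, via 2'-hydroxy epoxychalcone 6 (not isolated)
Conditions: HCl, MeOH–THF, 50 °C
Reagents that add atoms: none
Why: Acid removes the MOM group and the freed phenol opens the epoxide at the benzylic Cβ (6-endo-tet, favoured by the 4-benzyloxyphenyl group) with inversion, while the Cα–O bond stays untouched, which gives the 2,3-trans (2R,3R) dihydroflavonol.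

Step 5
Reactants: 7 (2R,3R)-dihydroflavonol
Product: 8 (2R,3S,4R)-7-(benzyloxy)-2-[4-(benzyloxy)phenyl]chroman-3,4-diol
Conditions: NaBH4, MeOH–THF, 0 °C
Reagents that add atoms: none
Why: Borohydride reduction of 2,3-trans-dihydroflavonols is known to give mainly the 3,4-trans diol, and the C4 configuration is erased in step 6 in any case.

Step 6
Reactants: 8 (2R,3S,4R)-flavan-3,4-diol; 9 1,2-bis(benzyloxy)benzene
Product: 10 (2R,3S,4R)-7-(benzyloxy)-2-[4-(benzyloxy)phenyl]-4-[3,4-bis(benzyloxy)phenyl]chroman-3-ol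
Conditions: BF3·OEt2, 9 (large excess), CH2Cl2, −20 to 0 °C, slow addition of 8
Reagents that add atoms: none
Why: Friedel–Crafts alkylation that copies the biogenetic C4-to-ring-E coupling, in which BF3 ionises the 4-OH to the flavan-4-yl cation (stabilised by the para 7-benzyloxy group) and the arene attacks through the carbon para to one benzyloxy group, from the face anti to the 3-OH, which sets the all-equatorial 3,4-trans (4R) centre.

Step 7
Reactants: 11 1,3-bis(benzyloxy)benzene
Product: 12 2,4-bis(benzyloxy)-1-iodobenzene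
Conditions: NIS, TFA (cat.), MeCN, 0 °C to rt
Reagents that add atoms: N-iodosuccinimide, O=C1CCC(=O)N1I
Why: Electrophilic aromatic iodination goes to C4, which is ortho to one and para to the other ether oxygen and less hindered than C2.

Step 8
Reactants: 12 2,4-bis(benzyloxy)-1-iodobenzene; 13 prop-2-en-1-ol
Product: 14 3-[2,4-bis(benzyloxy)phenyl]propanal
Conditions: Pd(OAc)2 (cat.), Bu4NCl, NaHCO3, DMF, 50 °C
Reagents that add atoms: none
Why: Jeffery–Heck arylation of allyl alcohol, in which terminal carbopalladation is followed by β-hydride elimination towards the carbinol carbon and the enol tautomerises to the aldehyde.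

Step 9
Reactants: 14 3-[2,4-bis(benzyloxy)phenyl]propanal
Product: 15 (2S)-1-[2,4-bis(benzyloxy)phenyl]-3-oxopropan-2-yl benzoate
Conditions: (S)-2-tritylpyrrolidine (cat.), (BzO)2, hydroquinone (cat.), THF, 0 °C to rt
Reagents that add atoms: dibenzoyl peroxide, O=C(OOC(=O)c1ccccc1)c1ccccc1
Why: Enamine-catalysed α-benzoyloxylation, in which the trityl group shields one face of the E-enamine so that the peroxide oxygen is taken up on the other face, which sets the future C3(F) as S.

Step 10
Reactants: 10 4-arylflavan-3-ol; 15 (S)-α-benzoyloxy aldehyde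
Product: 17 isochroman in which O3(C) and C1'(E) of 10 are bridged by the former aldehyde CH (R, H on the same face as H3(C)), this CH carrying the (1S)-1-(benzoyloxy)-2-[2,4-bis(benzyloxy)phenyl]ethyl group, via oxocarbenium ion 16 (not isolated)
Conditions: TMSOTf (cat.), 4 Å MS, CH2Cl2 (high dilution), −40 to −10 °C
Reagents that add atoms: none
Why: The aldehyde and the 3-OH of ring C condense under TMSOTf to oxocarbenium ion 16, whose carbon is attacked by C1'(E), para to the 4'-benzyloxy group, and loss of a proton rearomatises ring E, which is an oxa-Pictet–Spengler reaction. The closest known reaction type is the closure of 2-(3,4-dioxyphenyl)ethanols with aldehydes to 1-substituted 6,7-dioxyisochromans, which is also known for flavan-3-ols, whose 3-OH and catechol ring condense with ketones under BF3·OEt2. Ring G closes in the 6-endo-trig mode onto the C=O+ bond and is trans-fused to ring C because O3 and the 4-aryl group are both equatorial. The new centre C2(F) should place its side chain pseudo-equatorial (1,3-cis to C2(C) across the ring oxygen), but its configuration is of no consequence because step 11 ionises it again. The step needs site selectivity for the hindered C1'(E) over the more nucleophilic C6/C8 of rings A and D, and the tether secures it: only C1'(E) reaches the cation through a six-membered transition state, the ortho carbons of ring B are meta to their oxygen, C5(A) is meta to both of its oxygens, and dilution holds back intermolecular attack. C3(F) should keep its configuration because the reaction is run cold and without base.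

Step 11
Reactants: 17 isochroman
Product: 19 (2R,3S)-2-{2-[(2R,3S,4R)-3-acetoxy-7-(benzyloxy)-2-[4-(benzyloxy)phenyl]chroman-4-yl]-4,5-bis(benzyloxy)phenyl}-7-(benzyloxy)chroman-3-yl benzoate, via dioxolan-2-ylium ion 18 (not isolated)
Conditions: Ac2O (excess), TMSOTf (cat.), CH2Cl2, −40 to 0 °C
Reagents that add atoms: acetic anhydride, CC(=O)OC(C)=O
Why: Proposed new method: acetyl triflate made in situ should acylate the only dialkyl-type ether oxygen, O3(C), and the C2(F)–O bond then ionises because this carbon is benzylic and para to O4'; the neighbouring benzoate captures the cation as the less hindered trans-dioxolan-2-ylium ion 18, and the ortho benzyloxy oxygen of ring D opens 18 at C2(F) with inversion (6-exo-tet) and passes its benzyl group on to acetate, which gives the 2,3-trans (2R) chroman irreversibly because O3(C) is now an ester and the aryl ether oxygens of rings C and F are far poorer acyl acceptors; the closest known reaction types are the acylative cleavage of isochromans and benzyl ethers with an acyl halide or anhydride and a Lewis acid, the acyloxonium-mediated closure of 1,3-diarylpropane-1,2-diol orthoesters to 2,3-trans-flavan-3-ols, and debenzylative cycloetherification.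

Step 12
Reactants: 19 acetate benzoate
Product: 20 (2R,3S)-2-{2-[(2R,3S,4R)-7-(benzyloxy)-2-[4-(benzyloxy)phenyl]-3-hydroxychroman-4-yl]-4,5-bis(benzyloxy)phenyl}-7-(benzyloxy)chroman-3-ol
Conditions: NaOMe (cat.), MeOH–THF, rt
Reagents that add atoms: none
Why: Zemplén transesterification removes both esters, and no stereocentre is at risk because all phenols are still benzylated, so no quinone methide can form.

Step 13
Reactants: 20 penta-O-benzyl diol
Product: 21 guibourtinidol-(4α→6')-fisetinidol (target)
Conditions: H2 (1 atm), Pd(OH)2/C, THF–MeOH, rt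
Reagents that add atoms: none
Why: Hydrogenolysis of aryl benzyl ethers over Pearlman's catalyst is the standard last step for flavan-3-ols and leaves the cyclic benzylic C2–O1 bonds and the C4–aryl bond intact.

**Compound list**
1 | 1-[4-(benzyloxy)-2-hydroxyphenyl]ethan-1-one | CC(=O)c1ccc(OCc2ccccc2)cc1O | starting material
2 | 1-[4-(benzyloxy)-2-(methoxymethoxy)phenyl]ethan-1-one | CC(=O)c1ccc(OCc2ccccc2)cc1OCOC | intermediate
3 | 4-(benzyloxy)benzaldehyde | O=Cc1ccc(OCc2ccccc2)cc1 | starting material
4 | (E)-1-[4-(benzyloxy)-2-(methoxymethoxy)phenyl]-3-[4-(benzyloxy)phenyl]prop-2-en-1-one | O=C(/C=C/c1ccc(OCc2ccccc2)cc1)c1ccc(OCc2ccccc2)cc1OCOC | intermediate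
5 | [4-(benzyloxy)-2-(methoxymethoxy)phenyl]{(2R,3S)-3-[4-(benzyloxy)phenyl]oxiran-2-yl}methanone | O=C(c1ccc(OCc2ccccc2)cc1OCOC)[C@@H]1O[C@H]1c1ccc(OCc2ccccc2)cc1 | intermediate
6 | [4-(benzyloxy)-2-hydroxyphenyl]{(2R,3S)-3-[4-(benzyloxy)phenyl]oxiran-2-yl}methanone | O=C(c1ccc(OCc2ccccc2)cc1O)[C@@H]1O[C@H]1c1ccc(OCc2ccccc2)cc1 | intermediate
7 | (2R,3R)-7-(benzyloxy)-2-[4-(benzyloxy)phenyl]-3-hydroxychroman-4-one | c1ccccc1COc1ccc([C@H]2Oc3cc(OCc4ccccc4)ccc3C(=O)[C@@H]2O)cc1 | intermediate
8 | (2R,3S,4R)-7-(benzyloxy)-2-[4-(benzyloxy)phenyl]chroman-3,4-diol | c1ccccc1COc1ccc([C@H]2Oc3cc(OCc4ccccc4)ccc3[C@@H](O)[C@@H]2O)cc1 | intermediate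
9 | 1,2-bis(benzyloxy)benzene | c1ccccc1COc1ccccc1OCc1ccccc1 | starting material
10 | (2R,3S,4R)-7-(benzyloxy)-2-[4-(benzyloxy)phenyl]-4-[3,4-bis(benzyloxy)phenyl]chroman-3-ol | c1ccccc1COc1ccc([C@H]2Oc3cc(OCc4ccccc4)ccc3[C@@H](c3cc(OCc4ccccc4)c(OCc4ccccc4)cc3)[C@@H]2O)cc1 | intermediate
11 | 1,3-bis(benzyloxy)benzene | c1ccccc1COc1cccc(OCc2ccccc2)c1 | starting material
12 | 2,4-bis(benzyloxy)-1-iodobenzene | Ic1ccc(OCc2ccccc2)cc1OCc1ccccc1 | intermediate
13 | prop-2-en-1-ol (allyl alcohol) | C=CCO | starting material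
14 | 3-[2,4-bis(benzyloxy)phenyl]propanal | O=CCCc1ccc(OCc2ccccc2)cc1OCc1ccccc1 | intermediate
15 | (2S)-1-[2,4-bis(benzyloxy)phenyl]-3-oxopropan-2-yl benzoate | O=C[C@@H](OC(=O)c1ccccc1)Cc1ccc(OCc2ccccc2)cc1OCc1ccccc1 | intermediate
16 | oxocarbenium ion, O3(C) of 10 doubly bonded to the former aldehyde carbon of 15 | c1ccccc1COc1ccc([C@H]2Oc3cc(OCc4ccccc4)ccc3[C@@H](c3cc(OCc4ccccc4)c(OCc4ccccc4)cc3)[C@@H]2[O+]=C[C@@H](OC(=O)c2ccccc2)Cc2ccc(OCc3ccccc3)cc2OCc2ccccc2)cc1 | intermediate
17 | isochroman (ring G trans-fused to ring C; bridging CH is R and carries the (1S)-1-(benzoyloxy)-2-[2,4-bis(benzyloxy)phenyl]ethyl group) | c1ccccc1COc1ccc([C@H]2Oc3cc(OCc4ccccc4)ccc3[C@H]3c4cc(OCc5ccccc5)c(OCc5ccccc5)cc4[C@H]([C@@H](OC(=O)c4ccccc4)Cc4ccc(OCc5ccccc5)cc4OCc4ccccc4)O[C@H]23)cc1 | intermediate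
18 | trans-4,5-disubstituted 2-phenyl-1,3-dioxolan-2-ylium ion spanning C2(F)/C3(F), with O3(C) acetylated | c1ccccc1COc1ccc([C@H]2Oc3cc(OCc4ccccc4)ccc3[C@@H](c3cc(OCc4ccccc4)c(OCc4ccccc4)cc3[C@@H]3OC(c4ccccc4)=[O+][C@H]3Cc3ccc(OCc4ccccc4)cc3OCc3ccccc3)[C@@H]2OC(C)=O)cc1 | intermediate
19 | penta-O-benzyl target, 3(C)-acetate 3(F)-benzoate | c1ccccc1COc1ccc([C@H]2Oc3cc(OCc4ccccc4)ccc3[C@@H](c3cc(OCc4ccccc4)c(OCc4ccccc4)cc3[C@H]3Oc4cc(OCc5ccccc5)ccc4C[C@@H]3OC(=O)c3ccccc3)[C@@H]2OC(C)=O)cc1 | intermediate
20 | penta-O-benzyl target (both 3-OH free) | c1ccccc1COc1ccc([C@H]2Oc3cc(OCc4ccccc4)ccc3[C@@H](c3cc(OCc4ccccc4)c(OCc4ccccc4)cc3[C@H]3Oc4cc(OCc5ccccc5)ccc4C[C@@H]3O)[C@@H]2O)cc1 | intermediate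
21 | guibourtinidol-(4α→6')-fisetinidol, upper unit 2R,3S,4R, lower unit 2R,3S | Oc1ccc([C@H]2Oc3cc(O)ccc3[C@@H](c3cc(O)c(O)cc3[C@H]3Oc4cc(O)ccc4C[C@@H]3O)[C@@H]2O)cc1 | target

**Count**
Total steps: 13. Longest linear sequence: 10 (steps 1–6 and 10–13).

**Steps most likely to fail**

Step 11.
- What may go wrong: C-acetylation or benzyl transfer onto the electron-rich rings, capture of the cation by external acetate without loss of the benzyl group, or elimination towards the enol benzoate.
- The fallback uses known chemistry only. It sets out from 17 and comes back at 21.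
- Hydrogenolysis (H2, Pd(OH)2/C, EtOAc–MeOH) should give the hexaphenol isochroman benzoate F1.
- Ac2O with BF3·OEt2 at 0 °C acetylates all phenols and acetolyses ring G, giving the ring-opened octaacetate benzoate F2. Either epimer at the benzylic acetate serves.
- NH4OAc in aqueous MeOH under argon cleaves only the aryl acetates. The freed 4'-phenol then expels the benzylic acetate by 1,6-elimination to give the ring-E para-quinone methide F3.
- The ortho phenol of ring D adds to C2(F) of the quinone methide to give the hexaphenol acetate benzoate F4. Re-closure to ring G is blocked because O3(C) is still an acetate.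
- Brief NaOMe in MeOH at 0 °C under argon then gives 21. In this variant the 2,3-trans geometry rests on the equatorial preference in the closure, not on participation.

Step 10.
- What may go wrong: slow condensation of the hindered secondary alcohol, intermolecular attack of ring A or D carbons on the activated aldehyde, or loss of configuration at C3(F) by enolisation.
- The fallback raises the nucleophilicity of ring E instead of the strength of the acid. It sets out from 8 and comes back at 17.
- Condensation of 8 with free catechol (large excess, BF3·OEt2, dioxane) should give the 4-(3,4-dihydroxyphenyl)flavan-3-ol F5.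
- The free 4'-OH of this compound lets the closure with 15 run under the very mild acid known for hydroxytyrosol-type arylethanols and for unprotected flavan-3-ols (cat. p-TsOH, or BF3·OEt2 in dioxane, rt). This gives the catechol isochroman F6.
- Benzylation (BnBr, K2CO3, DMF) returns to 17.

Step 6.
- What may go wrong: self-condensation of the flavan-4-yl cation with C6 of another A ring, which outruns the weakly nucleophilic catechol diether, and incomplete facial selectivity at C4.
- The fallback is a halogen-capping tactic. It sets out from 8 and comes back at 10.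
- NBS (1 equiv, CH2Cl2, −78 to −20 °C) should brominate the most activated position, giving the 6-bromo flavan-3,4-diol F7.
- Arylation with 9 and BF3·OEt2 then meets no competing A-ring nucleophile and gives the 6-bromo 4-arylflavan-3-ol F8.
- Hydrodebromination (Pd(PPh3)4, HCO2Na, DMF, 80 °C) returns to 10.

**Further compounds**
F1 | step 11 | hexaphenol isochroman benzoate | Oc1ccc([C@H]2Oc3cc(O)ccc3[C@H]3c4cc(O)c(O)cc4[C@H]([C@@H](OC(=O)c4ccccc4)Cc4ccc(O)cc4O)O[C@H]23)cc1
F2 | step 11 | ring-opened octaacetate benzoate | CC(=O)Oc1ccc([C@H]2Oc3cc(OC(C)=O)ccc3[C@@H](c3cc(OC(C)=O)c(OC(C)=O)cc3[C@@H](OC(C)=O)[C@@H](OC(=O)c3ccccc3)Cc3ccc(OC(C)=O)cc3OC(C)=O)[C@@H]2OC(C)=O)cc1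
F3 | step 11 | ring-E para-quinone methide | Oc1ccc([C@H]2Oc3cc(O)ccc3[C@@H](C3=CC(=O)C(O)=CC3=C[C@@H](OC(=O)c3ccccc3)Cc3ccc(O)cc3O)[C@@H]2OC(C)=O)cc1
F4 | step 11 | hexaphenol 3(C)-acetate 3(F)-benzoate | Oc1ccc([C@H]2Oc3cc(O)ccc3[C@@H](c3cc(O)c(O)cc3[C@H]3Oc4cc(O)ccc4C[C@@H]3OC(=O)c3ccccc3)[C@@H]2OC(C)=O)cc1
F5 | step 10 | (2R,3S,4R)-7-(benzyloxy)-2-[4-(benzyloxy)phenyl]-4-(3,4-dihydroxyphenyl)chroman-3-ol | c1ccccc1COc1ccc([C@H]2Oc3cc(OCc4ccccc4)ccc3[C@@H](c3cc(O)c(O)cc3)[C@@H]2O)cc1
F6 | step 10 | catechol isochroman (17 with free O3' and O4') | c1ccccc1COc1ccc([C@H]2Oc3cc(OCc4ccccc4)ccc3[C@H]3c4cc(O)c(O)cc4[C@H]([C@@H](OC(=O)c4ccccc4)Cc4ccc(OCc5ccccc5)cc4OCc4ccccc4)O[C@H]23)cc1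
F7 | step 6 | (2R,3S,4R)-7-(benzyloxy)-2-[4-(benzyloxy)phenyl]-6-bromochroman-3,4-diol | c1ccccc1COc1ccc([C@H]2Oc3cc(OCc4ccccc4)c(Br)cc3[C@@H](O)[C@@H]2O)cc1
F8 | step 6 | (2R,3S,4R)-7-(benzyloxy)-2-[4-(benzyloxy)phenyl]-4-[3,4-bis(benzyloxy)phenyl]-6-bromochroman-3-ol | c1ccccc1COc1ccc([C@H]2Oc3cc(OCc4ccccc4)c(Br)cc3[C@@H](c3cc(OCc4ccccc4)c(OCc4ccccc4)cc3)[C@@H]2O)cc1
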